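Take the ratio 1.06 for the flask: [impurity] over [free catalyst] as charged, the poison ratio. Once free catalyst + impurity -> spent catalyst (catalyst poisoning), taken one to one, has run its course, a ratio below one leaves one minus the ratio of the catalyst free. A ratio above one leaves no free catalyst, and one minus its inverse of the impurity.

| flask | starting material | free catalyst | impurity | temperature | remark | time |
|---|---|---|---|---|---|---|
| dawn | 3 M | 33 mM | 35 mM | −20 °C | the very flask that is asked about, followed so far |  |
| autumn | 3 M | 33 mM | 18 mM | −25 °C | run made earlier |  |
| flask | 3.0 M | 33 mM | 35 mM | −20 °C |  | 10 min |

- dawn (time / min: target / %): 0.500: 4; 0.833: 8; 1.33: 5; 2.00: 11; 4.00: 6; 6.00: 10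
- autumn (time / s: target / %): 10.0: 3; 15.0: 1; 25.0: 8; 40.0: 15; 80.0: 35; 120: 47

(standard deviation of a reading: 2 percentage points)

- west: at 10 min take out 90% of the target then present, then wait 10 min
- north-west: at 10 min raise the temperature by 15 K, then wait 10 min
- north: at 10 min add free catalyst, 50.0% of the amount charged, then wait 10 min
- north-east: change nothing and wait 10 min more

- removed target is counted in
- what was read earlier has a scatter of 2 percentage points, one standard deviation
- steps under discussion: starting material -> intermediate; free catalyst + intermediate -> free catalyst + target; starting material -> uncatalysed product; free catalyst + impurity -> spent catalyst
- additions bring no volume worth counting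

- target, in percent of the starting material first charged, at 10 min
- the option that brings most further target ("none" if no option brings more than 2 percentage points) (west / north-west / north / north-east / none)
- target present, with what was taken out counted in, in percent of the starting material first charged, after west
- target present, with what was taken out counted in, in percent of the starting material first charged, after north-west

Try the ratio on the autumn run first: 0.545 leaves 45.5% of the catalyst free, or 15.0 mM, and target there climbs to 47% at 120 s. In the dawn run, which is the flask itself followed so far, the ratio stands above one, and from 0.833 min on the target readings scatter about one level with no trend to read. Average the last 5 dawn readings to get 8.00%, and reckon that for the flask at 10 min. With the ratio above one, expect west, north-west and north-east to add nothing. North lowers the ratio to 0.707, which leaves 14.5 mM free, close to the autumn level. The 10 min of waiting is also longer than the autumn run's 120 s, so my choice is north.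

The forecast says 7.7% (range 6.3% to 9.2%), a little below my plateau. It gives 7.7% after west, 7.7% after north-west, and best north, holding that “the catalyst has been destroyed”.

The flask gives 8.90%, then 8.90% after west and 8.90% after north-west. North-east brings 0 percentage points, north brings 51 points, and the best option is north.

    starting material → intermediate (k = 0.0270 /s, Ea = 77.0 kJ/mol)
    free catalyst + intermediate → free catalyst + target (k = 2.40 /M/s, Ea = 38.0 kJ/mol)
    starting material → uncatalysed product (k = 0.0180 /s, Ea = 63.0 kJ/mol)
    free catalyst + impurity → spent catalyst (k = 15.0 /M/s, Ea = 47.0 kJ/mol)
    (constants at −20 °C)

Read the flask at 10.0 min as a store: intermediate stands at 51.1% of the starting material charged, beside 8.90% target, with free catalyst at 0% of its charge. The ratio 1.06 stands above one, and one minus its inverse gives 5.71% of the impurity left; the flask holds 5.71%. Now charge 0.056 M of free catalyst at the start, as in the neighbouring flask. Its ratio is 0.625, so reckon 37.5% of the catalyst free; that flask holds 37.5%. Its intermediate stands at 0%, its uncatalysed product at 40.0%, and its target at 60.0%.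

Readings and results come from a simulation for substances that don't exist; the scatter is artificial.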